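## Retrosynthetic overview
1. 7 ⇒ 6: the oxirane is installed last, by OH-directed epoxidation of the C1=C6 bond of a trans-dienol monobenzoate.
2. 6 ⇒ 5: the C2–OH/C3–OBz pair comes from anti-SN2′ opening of an oxanorbornadiene by benzoic acid. The bridge oxygen stays behind as C2–OH.
3. 5 ⇒ 3: CO2Me is converted to CH2OBz.
4. 3 ⇒ 1 + 2: an enantioselective alkyne Diels–Alder reaction closes the six-membered carbocycle and the second 2,5-dihydrofuran ring of the bicycle in one operation. It also fixes the absolute configuration.
5. Ring order: carbocycle and oxa-bridge ring (step 1), bridge ring cleaved (step 4), oxirane (step 5).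

Assumption: the sense of induction of (R,S)-PPF-PtBu2 (step 4) is assigned by analogy with its oxabenzonorbornadiene reactions. If it is opposite, its equally available mirror image is used. The oxazaborolidinium salt (step 1) is also available in both hands, and its enantiomer is chosen so that (1S,4R)-3 is formed.

## Route

Step 1
Reactants: 1 furan; 2 methyl propiolate
Product: 3 methyl (1S,4R)-7-oxabicyclo[2.2.1]hepta-2,5-diene-2-carboxylate
Conditions: o-tolyl-oxazaborolidine·HNTf2 (20 mol %, whichever enantiomer leads to the 1S,4R adduct), 2 (5 equiv), 1 added over 8 h, CH2Cl2, −78 °C; Et3N quench at −78 °C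
Reagents that add atoms: none
Why: Proposed new method: the oxazaborolidinium ion binds the ester carbonyl of the rotamer-free ynoate and shields one face of its conjugated π bond, so furan adds in a concerted [4+2] from the open face and both bridgehead centres (1S,4R) arise together as the carbocycle and the new oxolene ring close, while slow addition of 1 to excess 2 limits a second furan addition to the strained adduct and the cold amine quench prevents acid-induced aromatisation; the closest known reaction types are oxazaborolidinium-catalysed enantioselective Diels–Alder reactions of furan with acrylates and of cyclopentadiene with ynones, and the Lewis-acid-accelerated furan–alkynoate cycloaddition.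

Step 2
Reactants: 3 methyl (1S,4R)-7-oxabicyclo[2.2.1]hepta-2,5-diene-2-carboxylate
Product: 4 [(1S,4R)-7-oxabicyclo[2.2.1]hepta-2,5-dien-2-yl]methanol
Conditions: DIBAL-H (2.2 equiv), CH2Cl2, −78 °C; Rochelle salt
Reagents that add atoms: none
Why: DIBAL-H reduces the enoate 1,2 to the allylic alcohol at low temperature without touching the bridge or either bridgehead centre.

Step 3
Reactants: 4 [(1S,4R)-7-oxabicyclo[2.2.1]hepta-2,5-dien-2-yl]methanol
Product: 5 [(1S,4R)-7-oxabicyclo[2.2.1]hepta-2,5-dien-2-yl]methyl benzoate
Conditions: BzCl (1.1 equiv), Et3N, DMAP (cat.), CH2Cl2, 0 °C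
Reagents that add atoms: benzoyl chloride, O=C(Cl)c1ccccc1
Why: DMAP-catalysed O-acylation of the primary alcohol runs under basic conditions, which the acid-labile bicycle tolerates, and no stereocentre is involved.

Step 4
Reactants: 5 [(1S,4R)-7-oxabicyclo[2.2.1]hepta-2,5-dien-2-yl]methyl benzoate
Product: 6 [(5R,6R)-5-(benzoyloxy)-6-hydroxycyclohexa-1,3-dien-1-yl]methyl benzoate
Conditions: [Rh(cod)Cl]2 (2.5 mol %), (R,S)-PPF-PtBu2 (6 mol %), BzOH (1.5 equiv), Et3N (1.5 equiv), THF, 40 °C
Reagents that add atoms: benzoic acid, O=C(O)c1ccccc1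
Why: In this Rh(I)-catalysed (Lautens-type) anti-SN2′ ring opening, exo-bound Rh inserts into the less hindered C4–O bond, whose dienyl-cation character is stabilised at substituted C2, and benzoate attacks the π-allyl at C6 from the endo face, so the new C–OBz centre is trans to the retained C1–O centre (the free OH of 6), while the matched ligand diverts any minor enantiomer of 5 into a separable regioisomer.

Step 5
Reactants: 6 [(5R,6R)-5-(benzoyloxy)-6-hydroxycyclohexa-1,3-dien-1-yl]methyl benzoate
Product: 7 [(1S,2S,3R,6R)-3-(benzoyloxy)-2-hydroxy-7-oxabicyclo[4.1.0]hept-4-en-1-yl]methyl benzoate (target)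
Conditions: VO(acac)2 (5 mol %), t-BuOOH (1.2 equiv, decane), CH2Cl2, 0 °C
Reagents that add atoms: tert-butyl hydroperoxide, CC(C)(C)OO
Why: In this hydroxyl-directed vanadium (Sharpless–Michaelson) epoxidation, the vanadate of the pseudoaxial allylic OH delivers oxygen only to the adjacent, more electron-rich trisubstituted alkene and on the OH face, which sets C1 and C6 with the oxirane cis to C2–OH and trans to C3–OBz.

## Compound list
1 | furan | c1ccoc1 | starting material
2 | methyl propiolate | C#CC(=O)OC | starting material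
3 | methyl (1S,4R)-7-oxabicyclo[2.2.1]hepta-2,5-diene-2-carboxylate | COC(=O)C1=C[C@H]2C=C[C@@H]1O2 | intermediate
4 | [(1S,4R)-7-oxabicyclo[2.2.1]hepta-2,5-dien-2-yl]methanol | OCC1=C[C@H]2C=C[C@@H]1O2 | intermediate
5 | [(1S,4R)-7-oxabicyclo[2.2.1]hepta-2,5-dien-2-yl]methyl benzoate | O=C(OCC1=C[C@H]2C=C[C@@H]1O2)c1ccccc1 | intermediate
6 | [(5R,6R)-5-(benzoyloxy)-6-hydroxycyclohexa-1,3-dien-1-yl]methyl benzoate | O=C(OCC1=CC=C[C@@H](OC(=O)c2ccccc2)[C@@H]1O)c1ccccc1 | intermediate
7 | [(1S,2S,3R,6R)-3-(benzoyloxy)-2-hydroxy-7-oxabicyclo[4.1.0]hept-4-en-1-yl]methyl benzoate | O=C(OC[C@@]12O[C@@H]1C=C[C@@H](OC(=O)c1ccccc1)[C@@H]2O)c1ccccc1 | target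

Total step count: 5. Longest linear sequence: 5.

## Steps most likely to fail

**Step 1.** The risks are a second furan addition, modest ee, and aromatisation of the adduct.
- The fallback sets out from 1 and comes back at 4.
- The alkyne is replaced by an alkene dienophile of proven enantioselectivity with furan.
- 2-Bromoacrolein with the N-tosyltryptophan-derived B-butyl oxazaborolidinone (10 mol %, CH2Cl2, −78 °C) gives (1S,2S,4S)-2-bromo-7-oxabicyclo[2.2.1]hept-5-ene-2-carbaldehyde F1 (CHO exo, Br endo).
- DBU in CH2Cl2 at 0 °C to rt removes HBr and gives (1S,4R)-7-oxabicyclo[2.2.1]hepta-2,5-diene-2-carbaldehyde F2.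
- Luche reduction (NaBH4, CeCl3, MeOH, −20 °C) then delivers 4.

**Step 4.** The risks are Rh- or acid-induced aromatisation of 5 or 6, and cleavage of the wrong C–O bond.
- The fallback sets out from 5 and comes back at 7.
- The order of events is reversed, so no aromatisable dienol is ever formed.
- Buffered mCPBA (NaHCO3, CH2Cl2, 0 °C) attacks the trisubstituted alkene of 5 from the exo face. This gives [(1S,2S,4R,5R)-3,8-dioxatricyclo[3.2.1.0(2,4)]oct-6-en-2-yl]methyl benzoate F3, which already carries the oxirane cis to the bridge oxygen.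
- The remaining strained alkene and bridge are then opened with BzOH/Et3N under [Rh(cod)2]OTf, (R,S)-PPF-PtBu2 and Bu4NI (THP, 60–80 °C), which gives 7 directly.
- This substrate is less reactive than 5, so the opening needs the more active cationic catalyst and heat.

**Step 5.** The risks are oxidation or dehydration of the dienol, and vanadium-induced opening of the vinyl epoxide.
- The fallback sets out from 6 and comes back at 7.
- The oxygen is brought in by cycloaddition instead of metal-peroxide transfer.
- Photooxygenation (O2, tetraphenylporphyrin, hν, CH2Cl2, −20 °C) adds singlet oxygen to the diene face syn to the free OH. This gives [(1S,4S,7S,8S)-7-(benzoyloxy)-8-hydroxy-2,3-dioxabicyclo[2.2.2]oct-5-en-1-yl]methyl benzoate F4.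
- P(OMe)3 (benzene, rt) attacks the less hindered peroxide oxygen on C4. The tertiary alkoxide then closes in a syn-SN2′ sense onto C6, giving 7.

## Further compounds
F1 | step 1 | (1S,2S,4S)-2-bromo-7-oxabicyclo[2.2.1]hept-5-ene-2-carbaldehyde | O=C[C@]1(Br)C[C@H]2C=C[C@@H]1O2
F2 | step 1 | (1S,4R)-7-oxabicyclo[2.2.1]hepta-2,5-diene-2-carbaldehyde | O=CC1=C[C@H]2C=C[C@@H]1O2
F3 | step 4 | [(1S,2S,4R,5R)-3,8-dioxatricyclo[3.2.1.0(2,4)]oct-6-en-2-yl]methyl benzoate | O=C(OC[C@@]12O[C@@H]1[C@H]3C=C[C@@H]2O3)c4ccccc4
F4 | step 5 | [(1S,4S,7S,8S)-7-(benzoyloxy)-8-hydroxy-2,3-dioxabicyclo[2.2.2]oct-5-en-1-yl]methyl benzoate | O=C(OC[C@@]12OO[C@@H](C=C1)[C@@H](OC(=O)c3ccccc3)[C@@H]2O)c4ccccc4
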